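All runs are calculated from invented constants; noise was put on by code.

Still left in the larch run after 30.0 h is 92.4% of the substrate charged, so I set aside the loss of substrate for now and read these runs, in which substrate takes up dissolved gas to give product, by their rates.

| flask | substrate | gas | remark | time |
|---|---|---|---|---|
| birch | 0.10 M | 79 mM (held) | run made earlier |  |
| larch | 0.40 M | 79 mM (held) | run made earlier |  |
| flask | 0.20 M | 79 mM (held) |  | 40 h |

| birch: time / h | birch: product / % | larch: time / h | larch: product / % |
|---|---|---|---|
| 2.50 | 0 | 1.50 | 0.6 |
| 4.00 | 0.1 | 5.00 | 1.6 |
| 6.00 | 2.0 | 10.0 | 2.0 |
| 10.0 | 1.4 | 15.0 | 4.4 |
| 15.0 | 3.0 | 20.0 | 5.1 |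
| 20.0 | 5.5 | 25.0 | 6.6 |
| 30.0 | 10.0 | 30.0 | 7.6 |

(readings scatter by 0.5 percentage points)

1. amount of product at 40 h, in percent of the substrate charged
2. the change that raises the amount of product at 40 h, in percent of the substrate charged most ("none" if none brings more than 2 percentage points) (green / violet / none)
3. amount of product at 40 h, in percent of the substrate charged, after green

- green: doubling the transfer coefficient of the gas, all else as stated
- violet: doubling the saturation concentration of gas, all else as stated

- the numbers in the tables scatter with a standard deviation of 0.5 percentage points
- at the start none of the gas is in solution

The larch product climbs in a roughly straight line from the start, at 1.01 mM h⁻¹ on average. I call this the crossing rate s, the rate at which gas enters solution, and I take that crossing as the rate-limiting step there. No gas is in solution at the start, and the birch product stands near nothing in the first readings and then grows roughly as the square of time. I let the rate of product stand short of s by a factor that falls by e in each lag, and the last birch reading then gives that run a lag of 45.6 h. The larch readings show no lag I can see, so I let the lag fall with the square of substrate, an uncertain order, which gives this flask 11.4 h. By 40 h the shortfall factor has fallen to hardly any, so the slowing adds up to s times the lag, 11.6 mM out of the 40.5 mM crossed, and I commit to 14.5%. Doubling s by green or by violet, with the lag held, adds about that much again, against the 2 percentage points that counts, but this does not tell the two changes apart.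

The forecast gives 14.5%, names violet and gives 25.5% after green, saying “Doubling saturation wins slightly because the driving force doubles without any loss to back-pressure”. It rests on the same readings as mine, so the closeness of the two is no check.

The flask gives 15.6%, and violet gains 13 points against 9.7 points for green, which reaches 25.3%.

    gas ⇌ reagent, rate k1*(csat - [reagent]) (kL = 0.0200 h⁻¹)
    substrate + reagent → product, rate k2*[substrate]^1.5*[reagent] (k = 0.700 L¹·⁵ mol⁻¹·⁵ h⁻¹)

Between 20.0 h and 40.0 h this flask makes product at 0.974 mM h⁻¹, close to s. In this flask, each step taken net, reagent is made 1.44 times faster than it is used up at 18.6 h and 1.17 times faster at 40.0 h, so making and using draw together. For the neighbour read at 144 h, with the same charge, s and the lag give 67.2%, and the computed neighbour holds 58.9% as product, with 41.1% of its substrate left.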